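Every diaryl ether is cut between the chain oxygen and the ring carbon that has an oxygenated carbon ortho or para to it, so rings A to F each equal a benzyl-protected quinone diazide and the chain grows from ring G by metal-carbene O–H insertion, every cycle freeing the next phenol. The key step exploits ring C, where C6 (bound to the ring D oxygen) lies ortho to oxygenated C1: a tris(benzyloxy) ortho-quinone diazide, diazo on C6 and carbonyl on C1, is inserted into the lone phenol of a benzylated D–E–F–G tetramer, forming the C6–O bond, rearomatising ring C and unveiling the C1 phenol in one operation.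

Key step: step 14

Remark on the chemistry: the target has no stereocentre and its diaryl ether axes are assumed to rotate freely, so nothing stereochemical has to be set; rings are lettered A (2,4,6-trihydroxyphenyl end) to G (3,4,5-trihydroxyphenoxy end), C1 of rings B to F being the oxygenated carbon that points towards ring A and C1 of ring A the hydroxylated carbon next to its ether carbon (C4 in rings B, D, F and C6 in rings A, C, E carry the oxygen pointing towards ring G).

Step 1
Reactants: 1 3,5-bis(benzyloxy)phenol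
Product: 2 3,5-bis(benzyloxy)-4-nitrosophenol
Conditions: NaNO2, AcOH, EtOH–H2O, 0 °C
Reagents that add atoms: sodium nitrite, [Na+].[O-]N=O
Why: Electrophilic C-nitrosation of a phenol is strongly para-directed by the hydroxyl group (as with 3-alkoxy- and 3,5-dialkylphenols), so the nitroso group should enter C4 between the two benzyloxy groups, any chelated ortho isomer being removed by crystallisation at this stable stage.

Step 2
Reactants: 2 3,5-bis(benzyloxy)-4-nitrosophenol
Product: 3 4-amino-3,5-bis(benzyloxy)phenol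
Conditions: Na2S2O4, THF–H2O, 50 °C, argon
Reagents that add atoms: none
Why: Dithionite reduction of a nitrosophenol (quinone monooxime tautomer) to the aminophenol is a classical electron-transfer reduction that cannot touch benzyl ethers because no hydrogenation catalyst is present; the air-sensitive amine is used at once.

Step 3
Reactants: 3 4-amino-3,5-bis(benzyloxy)phenol
Product: 5 3,5-bis(benzyloxy)-4-diazocyclohexa-2,5-dien-1-one, via diazonium chloride 4 (not isolated)
Conditions: NaNO2, 2 M HCl, MeCN–H2O, 0 °C; then NaHCO3 to pH 8, CH2Cl2 extraction, dark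
Reagents that add atoms: sodium nitrite, [Na+].[O-]N=O
Why: Diazotisation of a para-aminophenol gives a hydroxyarenediazonium salt whose acidic phenol is deprotonated by bicarbonate to the neutral para-quinone diazide, here stabilised by the two alkoxy donors flanking the diazo carbon.

Step 4
Reactants: 1 3,5-bis(benzyloxy)phenol
Product: 6 3,5-bis(benzyloxy)-2-nitrophenol
Conditions: 65% HNO3 (1.05 equiv), AcOH–CH2Cl2, −15 °C
Reagents that add atoms: nitric acid, O[N+](=O)[O-]
Why: Electrophilic aromatic nitration with one equivalent of acid at low temperature should favour the two equivalent ortho positions (each para to a benzyloxy group and less crowded than C4), and the hydrogen-bonded ortho-nitrophenol is easily separated by chromatography from the more polar 4-nitro regioisomer.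

Step 5
Reactants: 6 3,5-bis(benzyloxy)-2-nitrophenol
Product: 7 2-amino-3,5-bis(benzyloxy)phenol
Conditions: Na2S2O4, THF–EtOH–H2O, 60 °C, argon
Reagents that add atoms: none
Why: Dithionite reduction of an ortho-nitrophenol to the ortho-aminophenol is standard and chemoselective, leaving both benzyl ethers untouched.

Step 6
Reactants: 7 2-amino-3,5-bis(benzyloxy)phenol
Product: 9 3,5-bis(benzyloxy)-6-diazocyclohexa-2,4-dien-1-one, via diazonium chloride 8 (not isolated)
Conditions: NaNO2, 2 M HCl, MeCN–H2O, 0 °C; then NaHCO3 to pH 8, CH2Cl2 extraction, dark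
Reagents that add atoms: sodium nitrite, [Na+].[O-]N=O
Why: Diazotisation of an ortho-aminophenol followed by neutralisation is the classical preparation of ortho-quinone diazides, the diazonium phenolate being an isolable neutral species.

Step 7
Reactants: 10 3,4,5-trihydroxybenzaldehyde
Product: 11 3,4,5-tris(benzyloxy)benzaldehyde
Conditions: BnBr (3.3 equiv), K2CO3, DMF, 60 °C, argon
Reagents that add atoms: benzyl bromide, BrCc1ccccc1
Why: Williamson etherification of all three phenols proceeds readily because the aldehyde makes them acidic and the benzylic halide is a good SN2 electrophile; argon prevents oxidation of the pyrogallol before it is capped.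

Step 8
Reactants: 11 3,4,5-tris(benzyloxy)benzaldehyde
Product: 13 3,4,5-tris(benzyloxy)phenol, via aryl formate 12 (not isolated)
Conditions: mCPBA, CH2Cl2, 0 °C to rt; NaHCO3 wash; then K2CO3 (cat.), MeOH, rt
Reagents that add atoms: 3-chloroperoxybenzoic acid, OOC(=O)c1cccc(Cl)c1
Why: Baeyer–Villiger oxidation of an electron-rich benzaldehyde proceeds with migration of the aryl group to give the aryl formate, which methanolysis cleaves to the phenol.

Step 9
Reactants: 13 3,4,5-tris(benzyloxy)phenol
Product: 15 2-amino-3,4,5-tris(benzyloxy)phenol, via azo dye 14 (not isolated)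
Conditions: 4-diazoniobenzenesulfonate (preformed inner salt), NaOH, THF–H2O, 0 °C, argon; then Na2S2O4, 50 °C
Reagents that add atoms: 4-diazoniobenzenesulfonate, [O-]S(=O)(=O)c1ccc(cc1)[N+]#N
Why: Azo coupling of the phenolate, whose para position is blocked, can only take place at one of the two equivalent ortho carbons, and dithionite cleavage of the N=N bond leaves the ortho-aminophenol while the sulfanilate stays in water; this non-oxidising amination replaces nitric acid, which would be expected to oxidise the tetraoxygenated ring to a quinone.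

Step 10
Reactants: 15 2-amino-3,4,5-tris(benzyloxy)phenol
Product: 17 3,4,5-tris(benzyloxy)-6-diazocyclohexa-2,4-dien-1-one, via diazonium chloride 16 (not isolated)
Conditions: NaNO2, 2 M HCl, MeCN–H2O, 0 °C; then NaHCO3 to pH 8, CH2Cl2 extraction, dark, used promptly
Reagents that add atoms: sodium nitrite, [Na+].[O-]N=O
Why: Diazotisation and neutralisation of the ortho-aminophenol should give the ortho-quinone diazide as in step 6, the three alkoxy donors stabilising the diazonium phenolate enough for handling in the cold and dark.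

Step 11
Reactants: 13 3,4,5-tris(benzyloxy)phenol; 5 3,5-bis(benzyloxy)-4-diazocyclohexa-2,5-dien-1-one
Product: 18 3,5-bis(benzyloxy)-4-[3,4,5-tris(benzyloxy)phenoxy]phenol (dimer HO–F–G)
Conditions: Rh2(OAc)4 (2 mol%), 4 Å MS, 1,2-dichloroethane, 50 °C, dark; 5 added over several hours to 13 (3 equiv); excess 13 recovered
Reagents that add atoms: none
Why: Metal-carbene O–H insertion: the dirhodium catalyst expels N2 from 5, the phenol oxygen of 13 adds to the carbenoid carbon C4 and proton transfer aromatises ring F, while the threefold excess of inexpensive 13 and slow addition of 5 keep the freshly released ring F phenol from taking up a second diazide.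

Step 12
Reactants: 18 dimer phenol HO–F–G; 9 3,5-bis(benzyloxy)-6-diazocyclohexa-2,4-dien-1-one
Product: 19 3,5-bis(benzyloxy)-2-{3,5-bis(benzyloxy)-4-[3,4,5-tris(benzyloxy)phenoxy]phenoxy}phenol (trimer HO–E–F–G)
Conditions: Rh2(OAc)4 (2 mol%), 4 Å MS, 1,2-dichloroethane, 50 °C, dark; 9 (1.1 equiv) added slowly
Reagents that add atoms: none
Why: The same carbene O–H insertion joins C6 of ring E to the open ring F phenol oxygen and sets the vicinal oxygen pair of ring E, and mono-insertion should be favoured because the new ring E phenol has the bulky aryloxy group ortho to it.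

Step 13
Reactants: 19 trimer phenol HO–E–F–G; 5 3,5-bis(benzyloxy)-4-diazocyclohexa-2,5-dien-1-one
Product: 20 3,5-bis(benzyloxy)-4-[3,5-bis(benzyloxy)-2-{3,5-bis(benzyloxy)-4-[3,4,5-tris(benzyloxy)phenoxy]phenoxy}phenoxy]phenol (tetramer HO–D–E–F–G)
Conditions: Rh2(OAc)4 (2 mol%), 4 Å MS, 1,2-dichloroethane, 50 °C, dark; 5 (0.6 equiv) by syringe pump; unreacted 19 recovered and recycled
Reagents that add atoms: none
Why: Carbene O–H insertion of the para-quinone diazide into the ring E phenol forms the C4(ring D)–O bond, and since the liberated ring D phenol is more open than the ortho-aryloxy phenol of 19, the diazide is kept limiting and dilute so that a second insertion stays minor.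

Step 14
Reactants: 20 tetramer phenol HO–D–E–F–G; 17 3,4,5-tris(benzyloxy)-6-diazocyclohexa-2,4-dien-1-one
Product: 21 pentamer phenol HO–C–D–E–F–G (dodecabenzyl ether; the ring D oxygen of 20 bonded to C6 of a 1-hydroxy-3,4,5-tris(benzyloxy)phenyl ring C)
Conditions: Rh2(OAc)4 (2 mol%), 4 Å MS, 1,2-dichloroethane, 50 °C, dark; 17 (1.2 equiv) added slowly
Reagents that add atoms: none
Why: Rh2(OAc)4 (divalent rhodium) strips N2 from 17 to give a quinoid rhodium carbenoid whose C6 has aryl-cation character; the unhindered ring D phenol oxygen of 20 adds to C6 to form an oxonium ylide, and loss of the metal with proton transfer from the oxonium to the C1 oxygen rearomatises ring C as the ortho-aryloxyphenol 21. The closest known reaction type is the dirhodium- or copper-catalysed O–H insertion of ortho-quinone diazides and diazonaphthoquinones into alcohols and phenols, applied here to a more heavily oxygenated diazide and an oligomeric phenol. No ring is closed and no stereocentre is created, so neither a mode of closure nor a stereocontrol element is involved. The step needs O–H insertion to beat Wolff ring contraction, electrophilic attack on the electron-rich ring carbons or benzyl phenyl groups, benzyl ether ylide chemistry, insertion into water and a second insertion. Site selectivity is fixed by the position of the diazo carbon, catalysis in the dark at moderate temperature disfavours the Wolff pathway, molecular sieves and the high phenol-to-diazide ratio kept by slow addition favour the intermolecular O–H pathway, and the new C1 phenol, with the bulky oligomeric aryloxy group ortho to it, should react more slowly than the open ring D phenol. The C6 carbon, electron-rich and flanked by oxygen on both sides, would be a poor electrophile for nucleophilic aromatic substitution, whereas as the carbene carbon it is the electrophile by design.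

Step 15
Reactants: 21 pentamer phenol HO–C–D–E–F–G; 5 3,5-bis(benzyloxy)-4-diazocyclohexa-2,5-dien-1-one
Product: 22 hexamer phenol HO–B–C–D–E–F–G (tetradecabenzyl ether; the ring C C1 oxygen of 21 bonded to C4 of a 1-hydroxy-3,5-bis(benzyloxy)phenyl ring B)
Conditions: Rh2(OAc)4 (2 mol%), 4 Å MS, 1,2-dichloroethane, 50 °C, dark; 5 (0.6 equiv) by syringe pump; unreacted 21 recovered and recycled
Reagents that add atoms: none
Why: The carbene O–H insertion of step 13 is repeated on the ring C phenol, again with the para-quinone diazide limiting and slowly added because the released ring B phenol is less hindered than the phenol being arylated.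

Step 16
Reactants: 22 hexamer phenol HO–B–C–D–E–F–G; 9 3,5-bis(benzyloxy)-6-diazocyclohexa-2,4-dien-1-one
Product: 23 hexadecabenzyl heptamer HO–A–B–C–D–E–F–G (the ring B C1 oxygen of 22 bonded to C6 of a 1-hydroxy-3,5-bis(benzyloxy)phenyl ring A)
Conditions: Rh2(OAc)4 (2 mol%), 4 Å MS, 1,2-dichloroethane, 50 °C, dark; 9 (1.1 equiv) added slowly
Reagents that add atoms: none
Why: The carbene O–H insertion of step 12 is repeated on the open ring B phenol, and the ring A phenol it releases, hindered by the ortho-aryloxy chain, is left free because it is one of the hydroxyl groups of the target.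

Step 17
Reactants: 23 hexadecabenzyl heptamer
Product: 24 CNP0351377.0 (heptamer with seventeen free hydroxyl groups)
Conditions: H2 (1 atm), Pd(OH)2/C, degassed THF–MeOH, rt; filtration and concentration under argon
Reagents that add atoms: none
Why: Catalytic hydrogenolysis cleaves only the sixteen benzylic C–O bonds and leaves the six diaryl ether bonds intact, while degassed solvents and argon handling protect the oxidation-prone polyphenol.

Compound list
1 | 3,5-bis(benzyloxy)phenol | Oc1cc(OCc9ccccc9)cc(OCc9ccccc9)c1 | starting material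
2 | 3,5-bis(benzyloxy)-4-nitrosophenol | O=Nc1c(OCc9ccccc9)cc(O)cc1OCc9ccccc9 | intermediate
3 | 4-amino-3,5-bis(benzyloxy)phenol | Nc1c(OCc9ccccc9)cc(O)cc1OCc9ccccc9 | intermediate
4 | 2,6-bis(benzyloxy)-4-hydroxybenzenediazonium chloride | Oc1cc(OCc9ccccc9)c([N+]#N)c(OCc9ccccc9)c1.[Cl-] | intermediate (not isolated)
5 | 3,5-bis(benzyloxy)-4-diazocyclohexa-2,5-dien-1-one (para-quinone diazide for rings F, D, B) | O=C1C=C(OCc9ccccc9)C(=[N+]=[N-])C(OCc9ccccc9)=C1 | intermediate
6 | 3,5-bis(benzyloxy)-2-nitrophenol | Oc1cc(OCc9ccccc9)cc(OCc9ccccc9)c1[N+](=O)[O-] | intermediate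
7 | 2-amino-3,5-bis(benzyloxy)phenol | Nc1c(O)cc(OCc9ccccc9)cc1OCc9ccccc9 | intermediate
8 | 2,4-bis(benzyloxy)-6-hydroxybenzenediazonium chloride | Oc1cc(OCc9ccccc9)cc(OCc9ccccc9)c1[N+]#N.[Cl-] | intermediate (not isolated)
9 | 3,5-bis(benzyloxy)-6-diazocyclohexa-2,4-dien-1-one (ortho-quinone diazide for rings E, A) | O=C1C=C(OCc9ccccc9)C=C(OCc9ccccc9)C1=[N+]=[N-] | intermediate
10 | 3,4,5-trihydroxybenzaldehyde | O=Cc1cc(O)c(O)c(O)c1 | starting material
11 | 3,4,5-tris(benzyloxy)benzaldehyde | O=Cc1cc(OCc9ccccc9)c(OCc9ccccc9)c(OCc9ccccc9)c1 | intermediate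
12 | 3,4,5-tris(benzyloxy)phenyl formate | O=COc1cc(OCc9ccccc9)c(OCc9ccccc9)c(OCc9ccccc9)c1 | intermediate (not isolated)
13 | 3,4,5-tris(benzyloxy)phenol (ring G) | Oc1cc(OCc9ccccc9)c(OCc9ccccc9)c(OCc9ccccc9)c1 | intermediate
14 | 4-{(E)-[2,3,4-tris(benzyloxy)-6-hydroxyphenyl]diazenyl}benzenesulfonic acid (present as its sodium salt) | Oc1cc(OCc9ccccc9)c(OCc9ccccc9)c(OCc9ccccc9)c1/N=N/c1ccc(cc1)S(=O)(=O)O | intermediate (not isolated)
15 | 2-amino-3,4,5-tris(benzyloxy)phenol | Nc1c(O)cc(OCc9ccccc9)c(OCc9ccccc9)c1OCc9ccccc9 | intermediate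
16 | 2,3,4-tris(benzyloxy)-6-hydroxybenzenediazonium chloride | Oc1cc(OCc9ccccc9)c(OCc9ccccc9)c(OCc9ccccc9)c1[N+]#N.[Cl-] | intermediate (not isolated)
17 | 3,4,5-tris(benzyloxy)-6-diazocyclohexa-2,4-dien-1-one (ortho-quinone diazide for ring C) | O=C1C=C(OCc9ccccc9)C(OCc9ccccc9)=C(OCc9ccccc9)C1=[N+]=[N-] | intermediate
18 | dimer phenol HO–F–G, 3,5-bis(benzyloxy)-4-[3,4,5-tris(benzyloxy)phenoxy]phenol | Oc1cc(OCc9ccccc9)c(Oc2cc(OCc9ccccc9)c(OCc9ccccc9)c(OCc9ccccc9)c2)c(OCc9ccccc9)c1 | intermediate
19 | trimer phenol HO–E–F–G (heptabenzyl ether) | Oc1cc(OCc9ccccc9)cc(OCc9ccccc9)c1Oc1cc(OCc9ccccc9)c(Oc2cc(OCc9ccccc9)c(OCc9ccccc9)c(OCc9ccccc9)c2)c(OCc9ccccc9)c1 | intermediate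
20 | tetramer phenol HO–D–E–F–G (nonabenzyl ether) | Oc3cc(OCc9ccccc9)c(Oc4cc(OCc9ccccc9)cc(OCc9ccccc9)c4Oc4cc(OCc9ccccc9)c(Oc5cc(OCc9ccccc9)c(OCc9ccccc9)c(OCc9ccccc9)c5)c(OCc9ccccc9)c4)c(OCc9ccccc9)c3 | intermediate
21 | pentamer phenol HO–C–D–E–F–G (dodecabenzyl ether) | Oc3cc(OCc9ccccc9)c(OCc9ccccc9)c(OCc9ccccc9)c3Oc3cc(OCc9ccccc9)c(Oc4cc(OCc9ccccc9)cc(OCc9ccccc9)c4Oc4cc(OCc9ccccc9)c(Oc5cc(OCc9ccccc9)c(OCc9ccccc9)c(OCc9ccccc9)c5)c(OCc9ccccc9)c4)c(OCc9ccccc9)c3 | intermediate
22 | hexamer phenol HO–B–C–D–E–F–G (tetradecabenzyl ether) | Oc2cc(OCc9ccccc9)c(Oc3cc(OCc9ccccc9)c(OCc9ccccc9)c(OCc9ccccc9)c3Oc3cc(OCc9ccccc9)c(Oc4cc(OCc9ccccc9)cc(OCc9ccccc9)c4Oc4cc(OCc9ccccc9)c(Oc5cc(OCc9ccccc9)c(OCc9ccccc9)c(OCc9ccccc9)c5)c(OCc9ccccc9)c4)c(OCc9ccccc9)c3)c(OCc9ccccc9)c2 | intermediate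
23 | hexadecabenzyl heptamer HO–A–B–C–D–E–F–G | Oc1cc(OCc9ccccc9)cc(OCc9ccccc9)c1Oc2cc(OCc9ccccc9)c(Oc3cc(OCc9ccccc9)c(OCc9ccccc9)c(OCc9ccccc9)c3Oc3cc(OCc9ccccc9)c(Oc4cc(OCc9ccccc9)cc(OCc9ccccc9)c4Oc4cc(OCc9ccccc9)c(Oc5cc(OCc9ccccc9)c(OCc9ccccc9)c(OCc9ccccc9)c5)c(OCc9ccccc9)c4)c(OCc9ccccc9)c3)c(OCc9ccccc9)c2 | intermediate
24 | CNP0351377.0 | Oc1cc(O)c(Oc2cc(O)c(Oc3cc(O)c(O)c(O)c3Oc3cc(O)c(Oc4cc(O)cc(O)c4Oc4cc(O)c(Oc5cc(O)c(O)c(O)c5)c(O)c4)c(O)c3)c(O)c2)c(O)c1 | target

Total step count: 17 steps.
Longest linear sequence: 10 steps (steps 1, 2, 3, 11, 12, 13, 14, 15, 16, 17, from 3,5-bis(benzyloxy)phenol 1 to target 24).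

Steps most likely to fail

Step 14. The strongly donor-stabilised diazide may lose nitrogen sluggishly. Once activated, the carbenoid may be diverted into intramolecular arylation of a neighbouring benzyl phenyl ring, Wolff ring contraction or attack on electron-rich ring carbons before the dilute oligomeric phenol captures it. The fallback sets out from tetramer phenol 20 and takes ring C from aldehyde 11. Bromination of 11 with NBS in MeCN at the position ortho to the formyl group should give 2-bromo-3,4,5-tris(benzyloxy)benzaldehyde F1. Ullmann ether coupling of 20 with F1 (CuCl, 2,2,6,6-tetramethylheptane-3,5-dione, Cs2CO3, NMP, 110 °C), helped by the ortho-formyl group, should give the ring C aldehyde of the pentamer F2. Baeyer–Villiger oxidation with mCPBA should convert it into the aryl formate of the pentamer F3, and methanolysis (K2CO3, MeOH) returns to the route at pentamer phenol 21. This path also bypasses diazide 17 should step 10 prove troublesome.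

Step 13 (the same concern applies to step 15). The ring D phenol set free by the insertion is more accessible than the ortho-aryloxy phenol being arylated, so over-insertion into the product and low conversion of 19 may outweigh what slow addition can control. The fallback sets out from trimer phenol 19 and uses aminophenol 3 as the ring D source. Diazotisation of 3 with NaNO2 in aqueous HBr at 0 °C should give 2,6-bis(benzyloxy)-4-hydroxybenzenediazonium bromide F4, which is not isolated, and a Sandmeyer reaction with CuBr should convert it into 4-bromo-3,5-bis(benzyloxy)phenol F5. Protection with MOMCl and i-Pr2NEt gives 1,3-bis(benzyloxy)-2-bromo-5-(methoxymethoxy)benzene F6. A classical Ullmann ether synthesis between 19 and F6 (CuCl, 2,2,6,6-tetramethylheptane-3,5-dione, Cs2CO3, NMP, 120 °C), slow for a doubly alkoxy-flanked bromide but known for such phloroglucinol-type partners, should give the methoxymethyl ether of the tetramer F7, in which the ring D oxygen is masked so that no second arylation can occur. HCl in MeOH–THF removes the acetal and returns to the route at tetramer phenol 20.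

Step 17. Hydrogenolysis may stall as partially debenzylated intermediates precipitate or bind to the catalyst, and the free polyphenol may oxidise in air during isolation. The fallback sets out from hexadecabenzyl heptamer 23. Lewis-acid debenzylation with BCl3 and pentamethylbenzene as cation scavenger (CH2Cl2, −78 °C) is followed by acetylation of the crude product (Ac2O, pyridine) to the air-stable, chromatographable heptadecaacetate of the target F8. Deacetylation with HCl in degassed MeOH under argon returns to the route at target 24.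

Further compounds
F1 | step 14 | 2-bromo-3,4,5-tris(benzyloxy)benzaldehyde | O=Cc1cc(OCc9ccccc9)c(OCc9ccccc9)c(OCc9ccccc9)c1Br
F2 | step 14 | ring C aldehyde of the pentamer (21 with CHO in place of the ring C C1 hydroxyl) | O=Cc3cc(OCc9ccccc9)c(OCc9ccccc9)c(OCc9ccccc9)c3Oc3cc(OCc9ccccc9)c(Oc4cc(OCc9ccccc9)cc(OCc9ccccc9)c4Oc4cc(OCc9ccccc9)c(Oc5cc(OCc9ccccc9)c(OCc9ccccc9)c(OCc9ccccc9)c5)c(OCc9ccccc9)c4)c(OCc9ccccc9)c3
F3 | step 14 | aryl formate of pentamer phenol 21 | O=COc3cc(OCc9ccccc9)c(OCc9ccccc9)c(OCc9ccccc9)c3Oc3cc(OCc9ccccc9)c(Oc4cc(OCc9ccccc9)cc(OCc9ccccc9)c4Oc4cc(OCc9ccccc9)c(Oc5cc(OCc9ccccc9)c(OCc9ccccc9)c(OCc9ccccc9)c5)c(OCc9ccccc9)c4)c(OCc9ccccc9)c3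
F4 | step 13 | 2,6-bis(benzyloxy)-4-hydroxybenzenediazonium bromide | Oc1cc(OCc9ccccc9)c([N+]#N)c(OCc9ccccc9)c1.[Br-]
F5 | step 13 | 4-bromo-3,5-bis(benzyloxy)phenol | Oc1cc(OCc9ccccc9)c(Br)c(OCc9ccccc9)c1
F6 | step 13 | 1,3-bis(benzyloxy)-2-bromo-5-(methoxymethoxy)benzene | COCOc1cc(OCc9ccccc9)c(Br)c(OCc9ccccc9)c1
F7 | step 13 | methoxymethyl ether of tetramer phenol 20 | COCOc3cc(OCc9ccccc9)c(Oc4cc(OCc9ccccc9)cc(OCc9ccccc9)c4Oc4cc(OCc9ccccc9)c(Oc5cc(OCc9ccccc9)c(OCc9ccccc9)c(OCc9ccccc9)c5)c(OCc9ccccc9)c4)c(OCc9ccccc9)c3
F8 | step 17 | heptadecaacetate of the target | CC(=O)Oc1cc(OC(C)=O)c(Oc2cc(OC(C)=O)c(Oc3cc(OC(C)=O)c(OC(C)=O)c(OC(C)=O)c3Oc3cc(OC(C)=O)c(Oc4cc(OC(C)=O)cc(OC(C)=O)c4Oc4cc(OC(C)=O)c(Oc5cc(OC(C)=O)c(OC(C)=O)c(OC(C)=O)c5)c(OC(C)=O)c4)c(OC(C)=O)c3)c(OC(C)=O)c2)c(OC(C)=O)c1
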